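The earlier runs elm and maple, both at 0 °C with 0.55 mM of free catalyst, made target at 0.103 mM min⁻¹ and 0.104 mM min⁻¹ over 20.0 min, although elm held 7.4 mM of substrate and maple 5.5 mM. Two new flasks are now to be compared with them.

| flask | substrate | free catalyst | temperature | remark | time |
|---|---|---|---|---|---|
| elm | 7.4 mM | 0.55 mM | 0 °C | run made earlier |  |
| maple | 5.5 mM | 0.55 mM | 0 °C | run made earlier |  |
| south | 11 mM | 0.55 mM |  | at 0 °C until 20 min, from then on at −30 °C | 1.5 h |
| north-west | 11 mM | 1.2 mM |  | at −30 °C throughout | 1.0 h |

| run | time / min | target / % |
|---|---|---|
| elm | 1.33 | 1.7 |
| elm | 2.00 | 2.6 |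
| elm | 3.00 | 4.3 |
| elm | 5.00 | 6.9 |
| elm | 8.00 | 11.4 |
| elm | 12.0 | 16.9 |
| elm | 20.0 | 27.9 |
| maple | 1.00 | 1.8 |
| maple | 3.00 | 5.4 |
| maple | 5.00 | 9.3 |
| maple | 8.00 | 14.6 |
| maple | 10.0 | 19.3 |
| maple | 15.0 | 28.3 |
| maple | 20.0 | 37.7 |

(readings scatter by 0.3 percentage points)

- which of the two ends with the higher amount of target, in percent of the substrate charged ("neither" if they lie within 2 percentage points) (south / north-west / neither)
- target at the end, in percent of the substrate charged, south
- target at the end, in percent of the substrate charged, north-west

- what was read earlier has a scatter of 0.3 percentage points, one standard deviation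
- the earlier runs do not show what temperature does; that part of a forecast is a guess
- no earlier run changes the charge of free catalyst; that part of a forecast is a guess

Which numbers must we know well? The substrate charge left the rate unmoved within the scatter between elm and maple, so we let 11 mM serve as the divisor of the percentage. South's warm time and its catalyst charge pass in proportion into its answer, and the cold rate touches south through its tail. North-west stays at −30 °C, so its answer stands in inverse proportion to the slowdown on cooling, which no earlier run shows; proportionality to catalyst is likewise our guess.

One number carries the reckoning. Elm gives 5.33 min for the turnover time, the time in which one catalyst makes one target, and maple gives 5.31 min. By our own reckoning, each catalyst in south goes round 3.75 times before the change, which makes 18.8% of the substrate charged. North-west, reckoned with its own charge and time at the same turnover time, comes to 123% of the substrate charged, a figure that the slowdown on cooling divides. We guess that slowdown large enough to bring it below south's figure, so we commit to south.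

The forecast says south, with south at 23.5% (20.5% to 29%) and north-west at 8.5% (4% to 18%): “south's warm start should still win”.

South ends at 19.6% and north-west at 1.07%, so the flask with more target is south. The equations are these.

    catalyst intermediate B → free catalyst + target (k = 0.00321 s⁻¹, Ea = 87.0 kJ mol⁻¹)
    substrate + free catalyst → catalyst intermediate A (k = 71.8 L mol⁻¹ s⁻¹, Ea = 37.0 kJ mol⁻¹)
    catalyst intermediate A → catalyst intermediate B (k = 0.445 s⁻¹, Ea = 75.0 kJ mol⁻¹)
    2 catalyst intermediate A → spent catalyst (k = 0.273 L mol⁻¹ s⁻¹, Ea = 58.0 kJ mol⁻¹)
    (constants at 0 °C)

Given south's temperature programme, north-west ends at 42.1% instead of 1.07%. Catalyst intermediate B, the resting state, holds 99.4% of north-west's catalyst at the end, and the step out of it has 87.0 kJ mol⁻¹. That stretches the turnover time 113 times, where the forecast took 15, to 601 min, and north-west's 1.0 h then give 1.09%. For the neighbour like north-west kept at −15 °C, the turnover time becomes 49.3 min, which gives 13.3%, and that flask stores 13.4%.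

The readings stem from a simulated flask for an exercise; scatter was added.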